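The trap in these two runs is their early overlap. At 1.33 h Friday's run, with the smaller charge, stands at 6.0% of its charge and Saturday's at 6.1%, which looks like first order in starting material throughout.

in all of them: gas 23 mM (held)

| flask | starting material | remark | time |
|---|---|---|---|
| Friday's | 0.15 M | run made earlier |  |
| Saturday's | 0.60 M | run made earlier |  |
| flask | 0.30 M |  | 3.0 h |

| run | time / h | product / % |
|---|---|---|
| Friday's | 0.167 | 0.3 |
| Friday's | 0.500 | 1.3 |
| Friday's | 0.833 | 1.8 |
| Friday's | 1.33 | 6.0 |
| Friday's | 2.00 | 15.0 |
| Friday's | 2.50 | 22.6 |
| Friday's | 3.00 | 32.2 |
| Saturday's | 0.417 | 2.0 |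
| Saturday's | 0.833 | 1.7 |
| Saturday's | 1.33 | 6.1 |
| Saturday's | 1.50 | 7.7 |
| Saturday's | 2.00 | 11.4 |
| Saturday's | 2.50 | 18.4 |
| Saturday's | 3.00 | 24.3 |

(each reading ± 1 percentage point)

1. amount of product in percent of the starting material charged, at 10 min, 50 min and 3.0 h

- the numbers in the tables scatter by 1 percentage point (one standard deviation)
- at the start none of the gas is in solution

First order serves as the zero of the scale, since there the fraction of the charge converted at a fixed time doesn't depend on the charge. At 3.00 h the two runs stand at 32.2% and 24.3% for a charge ratio of 4.00, which gives 0.203, the charge exponent: how steeply the product fraction at a fixed time falls with the logarithm of the charge. The flask's charge lies at the geometric middle of the two, so its fraction at 3.0 h should be 28.0%.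

At 1.33 h the same exponent reads −0.0119, zero for readings that scatter by 1 percentage point. Early readings can therefore be pooled across charges, and the pair at 50 min gives 1.75%. A power of time from there to 3.0 h has exponent 2.16, which puts 10 min at 0.0537%.

That is the weak link, since the slow start, the induction period, steepens towards early times. The pooled stretch from 50 min to 1.33 h alone gives a power of 2.65, and with it 10 min falls to 0.0244%, the value committed to.

The forecast, which speaks of “a weak inverse dependence, perhaps saturation”, gives 0.2%, 2.2% and 28%, higher than this reckoning at the first two times.

The flask gives 0.0161%, 1.62% and 28.4%. At 3.00 h its starting material is down to 4.36%, while 67.2% of the charge stands as open intermediate.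

    starting material → open intermediate (k = 2.90 × 10⁻⁴ s⁻¹)
    partner → second intermediate (k = 0.00117 s⁻¹)
    open intermediate + second intermediate → product (k = 3.51 × 10⁻⁴ L mol⁻¹ s⁻¹)
    gas ⇌ partner, rate k4*(csat - [partner]) (kL = 0.0270 s⁻¹)

Carried from this flask to Saturday's charge at 1.50 h, a charge exponent of 0.203 turns 6.96% of product into 6.05%, and Saturday's reading at 1.50 h, which is no part of that exponent, is 7.7%.

The readings were computed for an exercise, and the scatter is random.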